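The earlier runs and the new flask are simulated with constants of no real substance.

How much of the free monomer still stands in chains at 3.0 min, and how long are those chains, when we charge as much protic impurity as monomer?

the same everywhere: free monomer 0.50 mM; initiator 10 µM
- summer: protic impurity 0.25 mM; run made earlier
- midnight: protic impurity 0.38 mM; run made earlier
- flask: protic impurity 0.500 mM; time 3.0 min

- summer (time / min: monomer in chains / %, free monomer / %): 0.833: 73.6, 6.2; 1.50: 72.1, 4.4; 2.50: 69.3, 3.9; 3.00: 69.3, 4.6
- midnight (time / min: monomer in chains / %, free monomer / %): 0.417: 63.3, 12.3; 1.00: 66.4, 4.7; 2.00: 62.2, 4.1; 3.00: 58.2, 3.9

(each reading ± 0.5 percentage points)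

- average number of monomer units in a chain (chains begun, living or dead) at 3.0 min
- part of the free monomer that has reacted at 3.0 min

- the average divides the monomer in chains by the number of chains begun, living and dead together
- the numbers in the tables scatter with a standard deviation of 0.5 percentage points
- the earlier runs do not show the number of chains; that part of a forecast is a guess

Reading down the tables, free monomer falls quickly and then stays low: the last rows show 4.6% in summer and 3.9% at midnight. Reading across those last rows, chains and free monomer fall short of the charge by 26.1% in summer and 37.9% at midnight.

We take that gap as monomer quenched one for one by impurity. Summer then keeps 47.8% of its impurity and midnight 50.1%. We call this the surviving share, the part of the charged impurity still there at 3.00 min. The charge rose 1.52 times, while the share went from 47.8% to 50.1%.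

Our reckoning freezes the midnight share for the flask. Quenching then takes 49.9% of the monomer. With free monomer at the midnight 3.9%, chains hold 46.2%. If the chains begun equal the initiator charge, the average is 23.1, and 96.1% has reacted.

The forecast gives 96.1% too, but a longer 24.6, with this caution: “The chain count is a guess”.

The flask gives 25.1 and 96.4%.

    free monomer + initiator → living end + monomer in chains (k = 3700 L mol⁻¹ s⁻¹)
    free monomer + living end → monomer in chains + living end, rate k2*[living end]*[free monomer] (k = 11000 L mol⁻¹ s⁻¹)
    monomer in chains + living end → free monomer + living end, rate k3*[living end] as long as [monomer in chains] is above zero (k = 0.310 s⁻¹)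
    living end + free monomer → dead end (k = 140 L mol⁻¹ s⁻¹)
    protic impurity + free monomer → quenched substrate (k = 78.0 L mol⁻¹ s⁻¹)

At 3.00 min in the flask, the quenching step alone gives free monomer a half-life of 0.54 min but impurity one of 8.2 min. Free monomer stands at 3.63% of its charge and impurity at 55% of its own, against the midnight share of 50.1%. Carried to the neighbour flask charged with 0.12 mM of impurity, that share gives 12.0% of the monomer quenched, and the neighbour holds 13.4%.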